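**Retrosynthetic overview**
1. The bridged pyran and the cyclohexane are opened first, at O–C(Me) and at the CH2–CH(quinolone B) bond. This leads back to carbinol 13, which should close both rings in acid through an o-quinone methide (step 7).
2. The CH that carries quinolone B is read as an acyl carbon. 3-Acyl-4-hydroxyquinolone 12 is then ketene 10 plus 4-hydroxy-1-methylquinolin-2-one (1).
3. Ketene 10 comes from Wolff ring contraction of α-diazo-oxepinone 9. The 2,2-dimethylpyran ring (O, CMe2, CH, CH, C-3 and C-4 of quinolone A) arises from a seven-membered ring that holds these six atoms plus the acyl carbon, placed between CMe2 and CH.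
4. Enabling feature: the pyran CH next to CMe2 carries exactly one exocyclic carbon, and its ring neighbour on that side is a quaternary, O-bearing carbon. Put back into the ring, the exocyclic carbon is a ketone whose only migrating group is CMe2 and whose only enolisable (diazotisable) position is that CH.
5. Compound 9 comes from enone 5, where an asymmetric 1,4-addition sets the one controlling stereocentre, and 5 comes from 1 plus 3-hydroxy-3-methylbutan-2-one. Ring order: oxepinone (step 2), pyran (step 5), then cyclohexane and bridged pyran (step 7).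

Key step: step 5

Assumption: the Rh/(R)-BINAP catalyst is taken to follow the facial sense known for 2-cycloalkenones (otherwise (S)-BINAP is used), and 1, 3 and 6 are taken to be catalogue chemicals.

Step 1
Reactants: 1 4-hydroxy-1-methylquinolin-2(1H)-one
Product: 2 4-chloro-1-methyl-2-oxo-1,2-dihydroquinoline-3-carbaldehyde
Conditions: POCl3, DMF, 0 to 60 °C; then ice, aq. NaOAc
Reagents that add atoms: phosphoryl chloride O=P(Cl)(Cl)Cl; N,N-dimethylformamide CN(C)C=O; water O
Why: Vilsmeier–Haack chloroformylation, the standard conversion of cyclic vinylogous acids of the 4-hydroxy-2-pyridone/coumarin type into 4-chloro-3-carbaldehydes, should formylate the nucleophilic C-3 and exchange the 4-OH for chloride in one pot; no stereocentre is formed.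

Step 2
Reactants: 2 4-chloro-1-methyl-2-oxo-1,2-dihydroquinoline-3-carbaldehyde; 3 3-hydroxy-3-methylbutan-2-one
Product: 5 2,2,7-trimethyloxepino[3,2-c]quinoline-3,6(2H,7H)-dione, via aryl ether aldehyde 4 (not isolated)
Conditions: NaH, THF, 0 °C; then DBU (0.3 equiv), 4 Å MS, 60 °C, 0.02 M
Reagents that add atoms: none
Why: Addition–elimination (SNAr) of the tertiary alkoxide at C-4, which is activated by the lactam and the formyl group, should be followed by an intramolecular aldol condensation in which only the methyl group can react because the O-bearing carbon is quaternary, so the seven-membered (Z)-enone is the only condensation product open to 4; no stereocentre is formed.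

Step 3
Reactants: 5 2,2,7-trimethyloxepino[3,2-c]quinoline-3,6(2H,7H)-dione; 6 (2-methylprop-1-en-1-yl)boronic acid
Product: 7 (5R)-2,2,7-trimethyl-5-(2-methylprop-1-enyl)-4,5-dihydrooxepino[3,2-c]quinoline-3,6(2H,7H)-dione
Conditions: Rh(acac)(C2H4)2 (3 mol %), (R)-BINAP (3.3 mol %), dioxane–H2O 10:1, 90 °C
Reagents that add atoms: none
Why: Rhodium-catalysed asymmetric 1,4-addition of an alkenylboronic acid to a cyclic enone (Hayashi–Miyaura reaction) should deliver the alkenyl group to the β-carbon next to the quinolone, the (R)-BINAP–Rh complex fixing the new stereocentre as R by the face selection known for five- to seven-membered 2-cycloalkenones.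

Step 4
Reactants: 7 (5R)-2,2,7-trimethyl-5-(2-methylprop-1-enyl)-4,5-dihydrooxepino[3,2-c]quinoline-3,6(2H,7H)-dione
Product: 9 (5R)-4-diazo-2,2,7-trimethyl-5-(2-methylprop-1-enyl)-4,5-dihydrooxepino[3,2-c]quinoline-3,6(2H,7H)-dione, via trifluoroacetyl ketone 8 (not isolated)
Conditions: LiHMDS, THF, −78 °C; CF3CO2CH2CF3; 5 % HCl quench; then MsN3, Et3N, H2O (1 equiv), MeCN, 23 °C
Reagents that add atoms: methanesulfonyl azide CS(=O)(=O)N=[N+]=[N-]; 2,2,2-trifluoroethyl trifluoroacetate FC(F)(F)COC(=O)C(F)(F)F (atoms in 8 only)
Why: Detrifluoroacetylative diazo transfer (Regitz type) is the reliable way to α-diazotise simple ketones, and C-4 is the sole enolisable position here because C-2 is quaternary; the stereocentre at C-5 is not involved.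

Step 5
Reactants: 9 (5R)-4-diazo-2,2,7-trimethyl-5-(2-methylprop-1-enyl)-4,5-dihydrooxepino[3,2-c]quinoline-3,6(2H,7H)-dione; 1 4-hydroxy-1-methylquinolin-2(1H)-one
Product: 12 (3S,4S)-3-[(4-hydroxy-1-methyl-2-oxoquinolin-3-yl)carbonyl]-2,2,6-trimethyl-4-(2-methylprop-1-enyl)-3,4-dihydropyrano[3,2-c]quinolin-5(6H)-one, via ketene 10 (not isolated), via enol ester 11 (not isolated)
Conditions: hν (390 nm LED), 1 (1.2 equiv), DMAP (1.5 equiv), MeCN–DMF 4:1, 20 °C; then dark, 50 °C
Reagents that add atoms: none
Why: Irradiation into the diazo n–π* band expels N2 from the s-Z-locked cyclic α-diazoketone with concerted 1,2-shift of the O-bearing CMe2 carbon from the carbonyl carbon to the diazo carbon (Wolff rearrangement), so the seven-membered oxepinone contracts to the 2,2-dimethyldihydropyran and the former ring carbonyl carbon leaves the ring as ketene 10. The closest known reactions are the photochemical Wolff ring contraction of cyclic α-diazoketones with in situ capture of the ketene by an O–H nucleophile, and the DMAP-mediated O-acylation/O→C acyl migration that turns 4-hydroxy-2-quinolones and 4-hydroxycoumarins into their 3-acyl derivatives. The only ring made is the pyran, and it is closed by ring contraction (a C→C shift inside the existing ring) rather than by a new cyclisation, while the bond to the second quinolone is intermolecular (1 adds through O-4 to give 11 and DMAP passes the acyl group on to the nucleophilic C-3). The new stereocentre C-3 of the pyran is α to an enolisable acyl group and should equilibrate under DMAP at 50 °C to the trans isomer, in which the acyl group and the C-4 alkenyl group are both pseudo-axial and so avoid the double gauche contact with the gem-dimethyl group and the A(1,3) contact with the C-5 lactam carbonyl; C-4 is untouched. The step needs migration of one group only and no free-carbene chemistry: the carbonyl carbon carries nothing but the CMe2 carbon, and the concerted photochemical pathway should outrun the 1,2-H shift from C-5–H and attack on the trisubstituted alkene that metal carbenes would favour. Light of 390 nm lies beyond the quinolone absorption, which should keep [2+2] photochemistry of the two lactam chromophores out.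

Step 6
Reactants: 12 (3S,4S)-3-[(4-hydroxy-1-methyl-2-oxoquinolin-3-yl)carbonyl]-2,2,6-trimethyl-4-(2-methylprop-1-enyl)-3,4-dihydropyrano[3,2-c]quinolin-5(6H)-one
Product: 13 (3R,4S)-3-[hydroxy(4-hydroxy-1-methyl-2-oxoquinolin-3-yl)methyl]-2,2,6-trimethyl-4-(2-methylprop-1-enyl)-3,4-dihydropyrano[3,2-c]quinolin-5(6H)-one (carbinol epimers)
Conditions: NaBH4, CeCl3·7H2O, MeOH–THF, −40 °C; pH 7 buffer
Reagents that add atoms: none
Why: Luche-type 1,2-reduction at low temperature should stop at the benzylic carbinol because elimination to the quinone methide, the gateway to over-reduction, is slow at −40 °C; the new carbinol centre may form as a mixture, which does not matter since it is ionised in step 7.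

Step 7
Reactants: 13 (3R,4S)-3-[hydroxy(4-hydroxy-1-methyl-2-oxoquinolin-3-yl)methyl]-2,2,6-trimethyl-4-(2-methylprop-1-enyl)-3,4-dihydropyrano[3,2-c]quinolin-5(6H)-one
Product: 16 paraensidimerin C, via quinone methide 14 (not isolated), via cyclohexene 15 (not isolated)
Conditions: TfOH (0.2 equiv), CH2Cl2–HFIP 4:1, −20 to 0 °C
Reagents that add atoms: none
Why: Acid ionisation of the carbinol gives the protonated o-quinone methide, the same acid moves the side-chain double bond through the tertiary cation into the 2-methylallyl position (14), and a 6-endo cation–olefin cyclisation followed by Markovnikov hydroalkoxylation of 15 (the polar sequence by which prenylated 4-hydroxy-2-quinolones cyclise in acid) should close the cyclohexane and the bridged pyran, the new benzylic centre being set by A(1,3) strain (the neighbouring ring C–H eclipses the exocyclic C=C, so the alkene tethered at the adjacent carbon attacks the face that places quinolone B equatorial and trans to the CMe2-bearing substituent) and the tertiary ether centre by the fact that the quinolone oxygen can reach the cation only from the face on which that quinolone stands.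

**Compound list**
1 | 4-hydroxy-1-methylquinolin-2(1H)-one | Cn1c(=O)cc(O)c2ccccc12 | starting material
2 | 4-chloro-1-methyl-2-oxo-1,2-dihydroquinoline-3-carbaldehyde | Cn1c(=O)c(C=O)c(Cl)c2ccccc12 | intermediate
3 | 3-hydroxy-3-methylbutan-2-one | CC(=O)C(C)(C)O | starting material
4 | 1-methyl-4-[(2-methyl-3-oxobutan-2-yl)oxy]-2-oxo-1,2-dihydroquinoline-3-carbaldehyde | Cn1c(=O)c(C=O)c(OC(C)(C)C(C)=O)c2ccccc12 | intermediate
5 | 2,2,7-trimethyloxepino[3,2-c]quinoline-3,6(2H,7H)-dione | Cn1c(=O)c2c(c3ccccc31)OC(C)(C)C(=O)C=C2 | intermediate
6 | (2-methylprop-1-en-1-yl)boronic acid | CC(C)=CB(O)O | starting material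
7 | (5R)-2,2,7-trimethyl-5-(2-methylprop-1-enyl)-4,5-dihydrooxepino[3,2-c]quinoline-3,6(2H,7H)-dione | Cn1c(=O)c2c(c3ccccc31)OC(C)(C)C(=O)C[C@@H]2C=C(C)C | intermediate
8 | 4-trifluoroacetyl derivative of 7 (spatial arrangement at C-5 as in 7, C-4 undefined) | Cn1c(=O)c2c(c3ccccc31)OC(C)(C)C(=O)C(C(=O)C(F)(F)F)[C@@H]2C=C(C)C | intermediate
9 | (5R)-4-diazo-2,2,7-trimethyl-5-(2-methylprop-1-enyl)-4,5-dihydrooxepino[3,2-c]quinoline-3,6(2H,7H)-dione | Cn1c(=O)c2c(c3ccccc31)OC(C)(C)C(=O)C(=[N+]=[N-])[C@@H]2C=C(C)C | intermediate
10 | (4S)-2,2,6-trimethyl-4-(2-methylprop-1-enyl)-3-(oxomethylidene)-3,4-dihydropyrano[3,2-c]quinolin-5(6H)-one (ketene) | Cn1c(=O)c2c(c3ccccc31)OC(C)(C)C(=C=O)[C@@H]2C=C(C)C | intermediate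
11 | 1-methyl-2-oxo-1,2-dihydroquinolin-4-yl ester of the ring-contracted pyranoquinolone-3-carboxylic acid (C-3 undefined) | Cn1c(=O)c2c(c3ccccc31)OC(C)(C)C(C(=O)Oc1cc(=O)n(C)c3ccccc13)[C@@H]2C=C(C)C | intermediate
12 | (3S,4S)-3-[(4-hydroxy-1-methyl-2-oxoquinolin-3-yl)carbonyl]-2,2,6-trimethyl-4-(2-methylprop-1-enyl)-3,4-dihydropyrano[3,2-c]quinolin-5(6H)-one (3,4-trans) | Cn1c(=O)c2c(c3ccccc31)OC(C)(C)[C@@H](C(=O)c1c(O)c3ccccc3n(C)c1=O)[C@@H]2C=C(C)C | intermediate
13 | (3R,4S)-3-[hydroxy(4-hydroxy-1-methyl-2-oxoquinolin-3-yl)methyl]-2,2,6-trimethyl-4-(2-methylprop-1-enyl)-3,4-dihydropyrano[3,2-c]quinolin-5(6H)-one (carbinol carbon undefined) | Cn1c(=O)c2c(c3ccccc31)OC(C)(C)[C@@H](C(O)c1c(O)c3ccccc3n(C)c1=O)[C@@H]2C=C(C)C | intermediate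
14 | 3-alkylidene-1-methylquinoline-2,4-dione (o-quinone methide) of the 3,4-trans pyranoquinolone that carries a 2-methylallyl group at C-4 | Cn1c(=O)c2c(c3ccccc31)OC(C)(C)[C@@H](C=C1C(=O)c3ccccc3N(C)C1=O)[C@@H]2CC(C)=C | intermediate
15 | all-trans cyclohexene-fused pyranoquinolone with the free 4-hydroxyquinolone on the allylic CH (double bond drawn between the methyl-bearing carbon and the adjacent CH) | Cn1c(=O)c2c(c3ccccc31)OC(C)(C)[C@@H]1[C@@H]2CC(C)=C[C@H]1c1c(O)c3ccccc3n(C)c1=O | intermediate
16 | paraensidimerin C | Cn1c(=O)c2c(c3ccccc31)OC(C)(C)[C@@H]1[C@@H]2C[C@]2(C)C[C@H]1c1c(c3ccccc3n(C)c1=O)O2 | target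

Total step count: 7. Longest linear sequence: 7 steps (from 1).

**Steps most likely to fail**

*Step 7.*
- The shift of the double bond into the 2-methylallyl position may be slower than loss of the proton next to the benzylic cation.
- The acid that closes the last ether may reversibly ionise the CMe2–O bond while quinolone B still has a free OH. The two quinolones would then exchange roles and the enantiomeric purity would erode.
- Facial selectivity of the cyclisation may be incomplete.

Fallback, setting out from 12 and coming back at 16. The three events are separated and strong acid is avoided. The trisubstituted alkene of 12 is first moved to the terminal position by decatungstate/cobaloxime contra-thermodynamic positional isomerisation (390 nm), which gives the 2-methylallyl ketone F1. Luche reduction gives the carbinol F2. A weak acid (diphenyl phosphate in HFIP, 0 °C) should then be enough for quinone methide formation and cyclisation to 15, which is isolated this time. The last ether is closed under neutral conditions by Co(salen)-catalysed hydrogen-atom-transfer hydroalkoxylation (N-fluorocollidinium salt, silane) to give 16.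

*Step 5.*
- Light may be filtered by the quinolone chromophores.
- A 1,2-hydrogen shift to the enone may compete with the Wolff shift.
- O→C migration of the hindered acyl group may stall at the enol ester stage.
- Equilibration at C-3 may remain incomplete.

Fallback, setting out from 7 and coming back at 12. The contraction is done by an ionic 1,2-shift, and the union is done separately. The lithium enolate of 7 is brominated (NBS, −78 °C) to the α-bromoketone F3. This ketone has no α'-hydrogen, so it should undergo the quasi-Favorskii (semibenzilic) ring contraction with NaOMe/MeOH to the trans methyl ester F4 after equilibration. Saponification gives the acid F5, and DCC/DMAP coupling with 1 (the standard C-acylation of 4-hydroxy-2-quinolones) gives 12.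

*Step 3.*
- Insertion into the hindered, aryl-conjugated enone may be slow and may lose to protodeboronation of the alkenylboronic acid.
- The face selection may be lower than for simple cycloalkenones.

Fallback, setting out from 1 and 3 and coming back at 7. The stereocentre is set before the seven-membered ring exists. Aldol condensation of 3 with 3-methylbut-2-enal gives the α'-hydroxy dienone F6. A Cu(II)–bis(oxazoline)-catalysed conjugate addition of 1 to this chelating acceptor gives the adduct F7. Selective triflation of the acidic enol (PhNTf2, Et3N) gives F8, and Cs2CO3 in MeCN should close the oxepinone by intramolecular addition–elimination of the tertiary alkoxide at C-4 to give 7.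

**Further compounds**
F1 | step 7 | (3S,4S)-3-[(4-hydroxy-1-methyl-2-oxoquinolin-3-yl)carbonyl]-2,2,6-trimethyl-4-(2-methylallyl)-3,4-dihydropyrano[3,2-c]quinolin-5(6H)-one | Cn1c(=O)c2c(c3ccccc31)OC(C)(C)[C@@H](C(=O)c1c(O)c3ccccc3n(C)c1=O)[C@@H]2CC(C)=C
F2 | step 7 | carbinol from F1 (carbinol carbon undefined) | Cn1c(=O)c2c(c3ccccc31)OC(C)(C)[C@@H](C(O)c1c(O)c3ccccc3n(C)c1=O)[C@@H]2CC(C)=C
F3 | step 5 | 4-bromo derivative of 7 (C-4 undefined) | Cn1c(=O)c2c(c3ccccc31)OC(C)(C)C(=O)C(Br)[C@@H]2C=C(C)C
F4 | step 5 | methyl trans-2,2,6-trimethyl-4-(2-methylprop-1-enyl)-5-oxo-3,4,5,6-tetrahydro-2H-pyrano[3,2-c]quinoline-3-carboxylate | Cn1c(=O)c2c(c3ccccc31)OC(C)(C)[C@@H](C(=O)OC)[C@@H]2C=C(C)C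
F5 | step 5 | carboxylic acid from F4 | Cn1c(=O)c2c(c3ccccc31)OC(C)(C)[C@@H](C(=O)O)[C@@H]2C=C(C)C
F6 | step 3 | (E)-2-hydroxy-2,7-dimethylocta-4,6-dien-3-one | CC(C)=C/C=C/C(=O)C(C)(C)O
F7 | step 3 | 4-hydroxy-3-(7-hydroxy-2,7-dimethyl-6-oxooct-2-en-4-yl)-1-methylquinolin-2(1H)-one (stereocentre as at C-5 of 7) | CC(C)=C[C@@H](CC(=O)C(C)(C)O)c1c(O)c2ccccc2n(C)c1=O
F8 | step 3 | 4-triflate of F7 | CC(C)=C[C@@H](CC(=O)C(C)(C)O)c1c(OS(=O)(=O)C(F)(F)F)c2ccccc2n(C)c1=O
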